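## Analysis of the target

Target 32 is a C40 carotenoid tetrol. Its chain runs from C7 to C7' with eight E double bonds and four methyl branches, ends in the C7'≡C8' triple bond conjugated with the C5'=C6' bond of cyclohexene ring B (stereocentre C3', R), and is attached at the other end to the fully substituted C6 of the saturated ring A. Ring A carries three stereocentres, C3, C5 and C6 (all S). The hydroxyls on C3 and C5 are cis to each other and to the chain carbon C7, and the C6 hydroxyl is trans to both, so C5/C6 form an anti diol of two quaternary carbinol carbons next to the C1 gem-dimethyl group. C3' is far from ring A, so the rings cannot control each other and the synthesis must be convergent. The sensitive elements are: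
- the polyene (light, oxygen, acid);
- the 9'E enyne, which lacks the steric bias of a normal ring–chain junction and isomerises to 9'Z once an allyl cation can form;
- the tertiary allylic C6 hydroxyl, which ionises under acid;
- the β-hydroxy relation of O5 to any carbonyl at C7 (retro-aldol).

The hard part is ring A: three oxygenated stereocentres, two of them contiguous and fully substituted, in defined absolute configuration. The plan rests on the fact that O3 and C7 are cis-1,4 across ring A. They can be the two atoms of a lactone bridge O3–C7(=O) across C3 and C6 of a cyclohexene with the C6 hydroxyl on the bridgehead. That 2-oxabicyclo[2.2.2]octenone is the [4+2] adduct of a 3-hydroxy-2-pyrone (C3, C4, C5 with its methyl, C6 with its hydroxyl, O3, C7) and a two-carbon dienophile (C1, C2).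

## Retrosynthetic reasoning

**C11=C12 and the silyl groups.** 32 is traced to its bis-silyl ether 31, and 31 is cut at C11=C12 into the C25 phosphonate 30 and the C15 aldehyde 19. The cut lies between two methyl-free carbons, so an E-selective phosphonate olefination suffices. Ring A is the electrophile because a phosphonium salt on that half would have to be made under acid, which the C6 allylic hydroxyl does not tolerate.

**C11'=C12' and the central C10 unit.** 30 is cut into the enynal 25 and the symmetric bisphosphonate 29, which comes from the commercial dialdehyde 26 through diol 27 and dibromide 28. One linchpin then serves both unions, and the forward reaction only has to stop after one olefination.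

**C6'–C7' (ring B to alkyne).** 25 comes by allylic oxidation from enynol 24, which is cut into enol triflate 22 and the E-enynol 23. The 9'E geometry is bought with 23 and never passes through an allyl cation. 22 follows from the silyl ether 21 of hydroxy ketone 20, which has a single α-hydrogen and carries C3'.

**C7=C8 and C9–C11.** 19 is the reduction product of nitrile 18, which is cut at C7=C8 into the ring aldehyde 16 and the C5 phosphonate 17. One olefination adds five carbons and the nitrile gives the aldehyde without a change of oxidation state elsewhere.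

**Oxidation level of C7 and masking of O3.** 16 comes from primary alcohol 15, which comes from bis-silyl ether 14 and tetraol 13. O3 must be masked before C7 is oxidised, because a cis-1,4 hydroxy aldehyde would close to the bridged lactol and be oxidised back to the lactone.

**C5–O, C4–H and the lactone.** 13 is the hydride reduction product of epoxy lactone 12, which is the epoxide of alkene 11. The rigid bicycle decides the face of oxygenation at C5, hydride enters at the less substituted C4, and the same reagent releases O3 and C7 from the lactone.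

**The second C1 methyl.** 11 comes from aldehyde 9 through hydrazone 10. The formyl group of the dienophile is only a carrier of activation and becomes the second methyl on C1, so the C1 epimers of 9 converge.

**Bonds C2–C3 and C1–C6 (key disconnection).** 9 is cut into pyrone 7 and enal 8. This creates carbocyclic ring A, both of these bonds and the stereocentres C3 and C6 in one catalytic operation.

**The pyrone.** 7 is the dehydration product of the keto aldehyde acid 5 (through enol acetate 6). 5 comes by ozonolysis from 4, and 4 comes by allylation, hydrolysis and decarboxylation from the oxalyl ester 1 and halide 2. A stabilised enolate is used because a free α-keto ester enolate would self-condense.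

## Alternatives that were turned down

Alternative 1: The acetylenic half is cut at C9'–CH3 and C10'–C11'. The ring B butadiyne A2 would be methylaluminated under zirconium catalysis at its terminal triple bond (methyl to C9', metal to C10', syn). After transfer to zinc, the alkenyl metal would be coupled under palladium catalysis with the iododienoate A3 to give the C20 trienynoate A1.
- For: 9'E follows from the syn course of carbometalation and a stereoretentive coupling, not from the purity of a purchased isomer, and A1 would allow a central C20 + C20 union.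
- Against: it only treats the easier half of 32. A2 needs extra steps beyond 22, a conjugated diyne can react at the internal triple bond or twice, and a pyrophoric alane is used in stoichiometric amount. A C20 electrophile from A1 would also call for a ring A C20 nucleophile, whose preparation under acid ring A does not tolerate.
- Comparison: on 9'E control alone it is as strong as the chosen route, arguably stronger, since the chosen route only has to preserve the geometry bought in 23. The chosen route offers a four-step ring B branch (20 to 25) and a solution for ring A.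

Alternative 2: Ring A is cut at C5–O with O3 as internal oxygen source. The epoxide A5 (oxirane trans to the C3 tert-butyl carbonate) would be opened under a Lewis acid at C5 by the carbonate carbonyl oxygen with inversion, with loss of the tert-butyl group, to give the cyclic carbonate A4; C6 keeps the oxirane oxygen.
- For: skeleton and C3 come from the ionone pool, the opening is stereospecific and gives O5 cis to O3 and trans to O6 as in 32, O3 and O5 are protected together, and A4 is already a C13 ketone.
- Against: it depends on A5, that is, on epoxidising a tetrasubstituted ring alkene trans to the C3 oxygen, where facial control is modest. The six-membered carbonate must span two axial positions against the axial C1 methyl. A fully substituted oxirane next to an enone can ionise under Lewis acid (retention, ring contraction). C9=C10 must still be built from a methyl ketone with E/Z mixtures.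
- Comparison: in step count to a ring A unit it is probably stronger. The chosen strategy offers absolute control of C3 and C6 from one catalytic event and a rigid template in which the C5 face is decided by the gem-dimethyl bridge, and it never exposes the 5,6-dioxygenated system to a Lewis acid.

Alternative 3: The triple bond C7'≡C8' is traced back to a carbonyl. The cross-conjugated dienone A7, made by aldol condensation, would add a lithiated silyl diazomethane; loss of lithium silanolate and nitrogen gives an alkylidene carbene whose 1,2-alkenyl shift gives the enyne acetal A6, which is the diethyl acetal of 25.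
- For: no palladium and no triflate, and 9'E is the thermodynamic result of an aldol condensation.
- Against: the carbonyl of A7 lies between a tetrasubstituted and a trisubstituted alkene, so addition is slow and dipolar or conjugate addition of the diazo reagent to the enone competes. The carbene can insert into nearby C–H bonds (ring methyls, acetal) instead of rearranging. A7 needs more steps than 22 plus 23.
- Comparison: it is as strong only in not depending on isomerically pure 23. The Sonogashira coupling of 22 with 23 reaches the same C15 unit in one well-precedented step, and this alternative also leaves ring A unsolved.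

Key step: step 5

Assumptions (remarks on the chemistry):
- Compounds 1, 2, 8, 17 (as its E/Z mixture), 20, 23 and 26 are taken as purchasable.
- The sense of induction in step 5 cannot be derived on paper for this diene/dienophile pair. The catalyst is used as the pseudo-enantiomer, quinidine- or quinine-derived, that delivers the drawn configuration of 9.

## Route

Step 1
Reactants: 1 diethyl 2-methyl-3-oxobutanedioate; 2 3-bromoprop-1-ene
Product: 3 diethyl 2-methyl-3-oxo-2-(prop-2-en-1-yl)butanedioate (racemic)
Conditions: K2CO3, acetone, reflux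
Reagents that add atoms: none
Why: C-alkylation of a doubly activated oxalyl ester enolate with an allylic halide; the stabilised enolate avoids the self-condensation of a free α-keto ester enolate, and the quaternary centre is lost again in step 2.

Step 2
Reactants: 3 allylated oxalyl diester
Product: 4 3-methyl-2-oxohex-5-enoic acid (racemic)
Conditions: 2 M HCl, AcOH, 100 °C
Reagents that add atoms: water, O
Why: acid hydrolysis of both esters and decarboxylation of the β-keto acid (oxalyl ester synthesis of α-keto acids); acid is used because hydroxide would cleave the non-enolisable β-dicarbonyl by a retro-Claisen reaction.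

Step 3
Reactants: 4 keto acid
Product: 5 3-methyl-2,5-dioxopentanoic acid (racemic; expected to exist largely as its cyclic lactol)
Conditions: O3, CH2Cl2, −78 °C; then Me2S, −78 °C → rt
Reagents that add atoms: ozone, [O-][O+]=O
Why: ozonolysis of the terminal alkene with reductive work-up; the aldehyde is released only now, under neutral conditions, so the 1,4-keto aldehyde never meets the hot mineral acid of step 2, which would favour Paal–Knorr closure to a furan.

Step 4
Reactants: 5 keto aldehyde acid
Product: 7 3-hydroxy-4-methyl-2H-pyran-2-one, via 4-methyl-2-oxo-2H-pyran-3-yl acetate 6 (not isolated)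
Conditions: Ac2O, NaOAc, 100 °C; concentrate; then 2 M HCl, THF, 50 °C
Reagents that add atoms: none
Why: enol lactonisation of a δ-aldehydo acid under acylating conditions (as in the dehydration of aldaric acids to 3-acetoxy-2-pyrones), then hydrolysis of the enol acetate; activation of the carboxyl group directs its oxygen, not the ketone oxygen, onto the aldehyde carbon, which gives the six-membered pyrone.

Step 5
Reactants: 7 3-hydroxy-4-methyl-2H-pyran-2-one; 8 2-methylprop-2-enal
Product: 9 (1S,4R)-4-hydroxy-5,8-dimethyl-3-oxo-2-oxabicyclo[2.2.2]oct-5-ene-8-carbaldehyde (both C8 epimers)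
Conditions: 9-O-benzylcupreidine or 9-O-benzylcupreine (O-demethylquinidine or O-demethylquinine 9-benzyl ether, 10 mol %; the pseudo-enantiomer is chosen for the required face), 8 (3 equiv), Et2O, −20 °C
Reagents that add atoms: none
Why: The quinuclidine nitrogen deprotonates the 3-hydroxyl of 7 and holds the dienolate as an ion pair while the 6'-hydroxyl hydrogen-bonds the carbonyl of 8; the dienolate adds through pyrone C6 to the β-carbon of 8 (bond C2–C3, carotenoid numbering) and the resulting enolate closes on pyrone C3, now an α-keto lactone carbonyl (bond C1–C6), a stepwise or strongly asynchronous [4+2]. The closest known reaction type is the amine-base-catalysed asymmetric Diels–Alder reaction of 3-hydroxy-2-pyrones with enones, acrylonitriles and related electron-poor alkenes; 7 and 8 add only a 4-methyl group and α-branching to that class. Carbocyclic ring A closes in the second bond formation by a 6-(enolexo)-exo-trig aldol addition, the lactone bridge being the ring of 7 itself. C1 of 9 (C3 of the target) is set in the Michael step by the face of the dienolate that the chiral ion pair leaves open, and C4 of 9 (C6 of the target) follows of necessity because the tethered enolate can only reach the same face. The configuration at C8 is irrelevant, since this carbon becomes the gem-dimethyl carbon C1. The step needs regioselectivity, secured by the polarity match of nucleophilic pyrone C6 with the enal β-carbon, enantiofacial selectivity, which rests on the catalyst, and a temperature low enough that the adduct neither reverts nor loses CO2.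

Step 6
Reactants: 9 bicyclic hydroxy aldehyde
Product: 11 (1S,4S)-4-hydroxy-5,8,8-trimethyl-2-oxabicyclo[2.2.2]oct-5-en-3-one, via tosylhydrazone 10 (not isolated)
Conditions: TsNHNH2, THF, rt; then catecholborane, CHCl3, 0 °C → rt; then NaOAc·3H2O, 60 °C
Reagents that add atoms: none
Why: Caglioti-type reductive deoxygenation through the tosylhydrazone (hydride adds to C=N, sulfinate leaves, the diazene loses N2) turns formyl into methyl and merges both C8 epimers; the conditions are not basic (no retro-aldol) and not hot enough for loss of CO2, and no CH2OH group arises that could translactonise onto C7.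

Step 7
Reactants: 11 bicyclic alkene lactone
Product: 12 (1S,2S,4S,5S)-1-hydroxy-2,8,8-trimethyl-3,6-dioxatricyclo[3.2.2.0^2,4]nonan-7-one (oxirane oxygen on the face of the lactone bridge)
Conditions: mCPBA, CH2Cl2, 0 °C → rt
Reagents that add atoms: 3-chloroperoxybenzoic acid, OOC(=O)c1cccc(Cl)c1
Why: Prilezhaev epoxidation of the trisubstituted C4=C5 bond; the peracid should approach from the side of the flat O–C(=O) bridge because the other face is screened by the C1 methyl that points over the alkene, which places the new C5–O bond cis to O3 and C7 and trans to the C6 hydroxyl.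

Step 8
Reactants: 12 epoxy lactone
Product: 13 (1R,2S,4S)-1-(hydroxymethyl)-2,6,6-trimethylcyclohexane-1,2,4-triol
Conditions: LiAlH4 (excess), THF, 0 °C → reflux; aq. potassium sodium tartrate
Reagents that add atoms: none
Why: hydride reduction of the lactone to the C7 alcohol and the C3 hydroxyl, and SN2 opening of the oxirane at the secondary C4 rather than the fully substituted C5; C5 keeps its oxygen with unchanged configuration, C4 becomes CH2, and C3 and C6 are untouched.

Step 9
Reactants: 13 tetraol
Product: 14 (1R,2S,4S)-4-[(tert-butyldimethylsilyl)oxy]-1-{[(tert-butyldimethylsilyl)oxy]methyl}-2,6,6-trimethylcyclohexane-1,2-diol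
Conditions: TBSCl (2.5 equiv), imidazole, DMF, rt → 40 °C
Reagents that add atoms: tert-butyl(chloro)dimethylsilane, CC(C)(C)[Si](C)(C)Cl
Why: silylation of the primary and the secondary hydroxyl; the two tertiary hydroxyls do not react with a silyl chloride.

Step 10
Reactants: 14 bis-silyl ether
Product: 15 (1R,2S,4S)-4-[(tert-butyldimethylsilyl)oxy]-1-(hydroxymethyl)-2,6,6-trimethylcyclohexane-1,2-diol
Conditions: HF·pyridine, pyridine, THF, 0 °C
Reagents that add atoms: none
Why: selective cleavage of a primary silyl ether in the presence of a secondary one with buffered fluoride; O3 stays masked so that oxidation at C7 cannot be followed by lactol closure and re-oxidation to the lactone.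

Step 11
Reactants: 15 primary alcohol
Product: 16 (1S,2S,4S)-4-[(tert-butyldimethylsilyl)oxy]-1,2-dihydroxy-2,6,6-trimethylcyclohexane-1-carbaldehyde
Conditions: SO3·pyridine, DMSO, iPr2NEt, CH2Cl2, 0 °C
Reagents that add atoms: none
Why: Parikh–Doering oxidation; activated DMSO oxidises the primary alcohol, leaves tertiary alcohols alone and cannot cleave the vicinal diol, and the mild base at 0 °C spares the retro-aldol-prone product, which is used at once.

Step 12
Reactants: 16 ring A aldehyde; 17 diethyl (3-cyano-2-methylprop-2-en-1-yl)phosphonate (E/Z mixture)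
Product: 18 (2E,4E)-5-[(1S,2S,4S)-4-[(tert-butyldimethylsilyl)oxy]-1,2-dihydroxy-2,6,6-trimethylcyclohexyl]-3-methylpenta-2,4-dienenitrile
Conditions: 17 (2.5 equiv), NaN(SiMe3)2 (2.4 equiv), THF, −78 °C; add 16; → 0 °C
Reagents that add atoms: none
Why: Horner–Wadsworth–Emmons olefination with a vinylogous phosphonate forms C7=C8 with E geometry and adds C8–C11; the preformed anion is too weak a base to deprotonate the tertiary hydroxyls, and any 9Z isomer should be removable by chromatography or equilibrated with a trace of iodine.

Step 13
Reactants: 18 C15 nitrile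
Product: 19 (2E,4E)-5-[(1S,2S,4S)-4-[(tert-butyldimethylsilyl)oxy]-1,2-dihydroxy-2,6,6-trimethylcyclohexyl]-3-methylpenta-2,4-dienal
Conditions: iBu2AlH (4 equiv), CH2Cl2, −78 °C; then aq. potassium sodium tartrate
Reagents that add atoms: water, O
Why: partial reduction of a conjugated nitrile to the aluminium imide and hydrolysis to the aldehyde; the hydroxyls only consume hydride and the silyl ether is inert.

Step 14
Reactants: 20 (4R,6R)-4-hydroxy-2,2,6-trimethylcyclohexan-1-one
Product: 21 (4R,6R)-4-[(tert-butyldimethylsilyl)oxy]-2,2,6-trimethylcyclohexan-1-one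
Conditions: TBSCl, imidazole, DMF, rt
Reagents that add atoms: tert-butyl(chloro)dimethylsilane, CC(C)(C)[Si](C)(C)Cl
Why: silyl protection of the secondary alcohol that becomes the C3' hydroxyl, needed for the enolate chemistry of step 15.

Step 15
Reactants: 21 silyloxy ketone
Product: 22 (4R)-4-[(tert-butyldimethylsilyl)oxy]-2,6,6-trimethylcyclohex-1-en-1-yl trifluoromethanesulfonate
Conditions: LiN(iPr)2, THF, −78 → 0 °C; then PhNTf2, −78 °C → rt
Reagents that add atoms: N-phenylbis(trifluoromethanesulfonimide), O=S(=O)(N(c1ccccc1)S(=O)(=O)C(F)(F)F)C(F)(F)F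
Why: enol triflate formation; the ketone has a single α-hydrogen, so only the tetrasubstituted C5'=C6' enolate can form, and the methyl-bearing stereocentre of 21 is removed on purpose while C3' is untouched.

Step 16
Reactants: 22 enol triflate; 23 (2E)-3-methylpent-2-en-4-yn-1-ol
Product: 24 (2E)-5-[(4R)-4-[(tert-butyldimethylsilyl)oxy]-2,6,6-trimethylcyclohex-1-en-1-yl]-3-methylpent-2-en-4-yn-1-ol
Conditions: Pd(PPh3)4 (5 mol %), CuI (10 mol %), iPr2NH, DMF, rt → 45 °C
Reagents that add atoms: none
Why: Sonogashira coupling of an alkenyl triflate with a terminal alkyne forms C6'–C7'; the E double bond of 23 is not involved and is carried over unchanged as the 9'E bond.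

Step 17
Reactants: 24 enynol
Product: 25 (2E)-5-[(4R)-4-[(tert-butyldimethylsilyl)oxy]-2,6,6-trimethylcyclohex-1-en-1-yl]-3-methylpent-2-en-4-ynal
Conditions: MnO2, CH2Cl2, rt
Reagents that add atoms: none
Why: chemoselective oxidation of an allylic alcohol on MnO2 under neutral conditions, which should not disturb the 9'E geometry.

Step 18
Reactants: 26 (2E,4E,6E)-2,7-dimethylocta-2,4,6-trienedial
Product: 27 (2E,4E,6E)-2,7-dimethylocta-2,4,6-triene-1,8-diol
Conditions: NaBH4, MeOH/THF, 0 °C
Reagents that add atoms: none
Why: 1,2-reduction of both conjugated aldehyde groups by borohydride.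

Step 19
Reactants: 27 diol
Product: 28 (2E,4E,6E)-1,8-dibromo-2,7-dimethylocta-2,4,6-triene
Conditions: PBr3, pyridine (cat.), Et2O, −15 °C; used crude
Reagents that add atoms: phosphorus tribromide, BrP(Br)Br
Why: conversion of primary allylic alcohols into bromides at low temperature; the all-E triene is the thermodynamic isomer, so allylic scrambling should not change the structure.

Step 20
Reactants: 28 dibromide
Product: 29 tetraethyl [(2E,4E,6E)-2,7-dimethylocta-2,4,6-triene-1,8-diyl]bis(phosphonate)
Conditions: P(OEt)3, 110 °C
Reagents that add atoms: triethyl phosphite, CCOP(OCC)OCC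
Why: Michaelis–Arbuzov reaction of a reactive allylic dibromide, driven by loss of bromoethane.

Step 21
Reactants: 25 enynal; 29 C10 bisphosphonate
Product: 30 diethyl [(2E,4E,6E,8E,10E)-13-[(4R)-4-[(tert-butyldimethylsilyl)oxy]-2,6,6-trimethylcyclohex-1-en-1-yl]-2,7,11-trimethyltrideca-2,4,6,8,10-pentaen-12-yn-1-yl]phosphonate
Conditions: 29 (3 equiv), NaN(SiMe3)2 (1 equiv relative to 25), THF, −78 °C; slow addition of 25; → 0 °C
Reagents that add atoms: none
Why: Horner–Wadsworth–Emmons olefination forms C11'=C12' with E geometry; an excess of the linchpin with one equivalent of base should hold the reaction at mono-olefination, and the basic low-temperature conditions give no allyl cation that could scramble 9'E.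

Step 22
Reactants: 30 C25 phosphonate; 19 C15 aldehyde
Product: 31 (3S,5S,6S,3'R)-3,3'-bis[(tert-butyldimethylsilyl)oxy]-7',8'-didehydro-5,6-dihydro-β,β-carotene-5,6-diol (all-E)
Conditions: 30 (1.2 equiv), NaN(SiMe3)2 (1.2 equiv), THF, −78 °C; add 19; → 0 °C; dark, argon
Reagents that add atoms: none
Why: Horner–Wadsworth–Emmons olefination forms C11=C12 with E geometry between two methyl-free carbons; the delocalised phosphonate anion is far less basic than a tertiary alkoxide, so the free 5,6-diol should remain protonated and intact.

Step 23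
Reactants: 31 bis-silyl ether
Product: 32 (3S,5S,6S,3'R)-7',8'-didehydro-5,6-dihydro-β,β-carotene-3,5,6,3'-tetrol (all-E)
Conditions: Bu4NF, AcOH, THF, 0 °C → rt; dark, argon
Reagents that add atoms: none
Why: fluoride cleavage of the two secondary silyl ethers, buffered so that neither acid (C6 hydroxyl) nor strong base acts on the polyene.

## Compound list

1 | diethyl 2-methyl-3-oxobutanedioate (racemic) | CCOC(=O)C(=O)C(C)C(=O)OCC | starting material
2 | 3-bromoprop-1-ene | C=CCBr | starting material
3 | diethyl 2-methyl-3-oxo-2-(prop-2-en-1-yl)butanedioate (racemic) | CCOC(=O)C(=O)C(C)(CC=C)C(=O)OCC | intermediate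
4 | 3-methyl-2-oxohex-5-enoic acid (racemic) | C=CCC(C)C(=O)C(O)=O | intermediate
5 | 3-methyl-2,5-dioxopentanoic acid (racemic) | O=CCC(C)C(=O)C(O)=O | intermediate
6 | 4-methyl-2-oxo-2H-pyran-3-yl acetate | CC(=O)OC1=C(C)C=COC1=O | intermediate
7 | 3-hydroxy-4-methyl-2H-pyran-2-one | CC1=C(O)C(=O)OC=C1 | intermediate
8 | 2-methylprop-2-enal | CC(=C)C=O | starting material
9 | (1S,4R)-4-hydroxy-5,8-dimethyl-3-oxo-2-oxabicyclo[2.2.2]oct-5-ene-8-carbaldehyde (C8 epimers) | O=C1O[C@@H]2C=C(C)[C@@]1(O)C(C)(C=O)C2 | intermediate
10 | N'-{[(1S,4R)-4-hydroxy-5,8-dimethyl-3-oxo-2-oxabicyclo[2.2.2]oct-5-en-8-yl]methylidene}-4-methylbenzenesulfonohydrazide | O=C1O[C@@H]2C=C(C)[C@@]1(O)C(C)(C=NNS(=O)(=O)c3ccc(C)cc3)C2 | intermediate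
11 | (1S,4S)-4-hydroxy-5,8,8-trimethyl-2-oxabicyclo[2.2.2]oct-5-en-3-one | O=C1O[C@@H]2C=C(C)[C@@]1(O)C(C)(C)C2 | intermediate
12 | (1S,2S,4S,5S)-1-hydroxy-2,8,8-trimethyl-3,6-dioxatricyclo[3.2.2.0^2,4]nonan-7-one | O=C1O[C@@H]2[C@@H]3O[C@]3(C)[C@@]1(O)C(C)(C)C2 | intermediate
13 | (1R,2S,4S)-1-(hydroxymethyl)-2,6,6-trimethylcyclohexane-1,2,4-triol | OC[C@]1(O)C(C)(C)C[C@H](O)C[C@]1(C)O | intermediate
14 | (1R,2S,4S)-4-[(tert-butyldimethylsilyl)oxy]-1-{[(tert-butyldimethylsilyl)oxy]methyl}-2,6,6-trimethylcyclohexane-1,2-diol | CC(C)(C)[Si](C)(C)OC[C@]1(O)C(C)(C)C[C@H](O[Si](C)(C)C(C)(C)C)C[C@]1(C)O | intermediate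
15 | (1R,2S,4S)-4-[(tert-butyldimethylsilyl)oxy]-1-(hydroxymethyl)-2,6,6-trimethylcyclohexane-1,2-diol | OC[C@]1(O)C(C)(C)C[C@H](O[Si](C)(C)C(C)(C)C)C[C@]1(C)O | intermediate
16 | (1S,2S,4S)-4-[(tert-butyldimethylsilyl)oxy]-1,2-dihydroxy-2,6,6-trimethylcyclohexane-1-carbaldehyde | O=C[C@]1(O)C(C)(C)C[C@H](O[Si](C)(C)C(C)(C)C)C[C@]1(C)O | intermediate
17 | diethyl (3-cyano-2-methylprop-2-en-1-yl)phosphonate (E/Z mixture) | CCOP(=O)(OCC)CC(C)=CC#N | starting material
18 | (2E,4E)-5-[(1S,2S,4S)-4-[(tert-butyldimethylsilyl)oxy]-1,2-dihydroxy-2,6,6-trimethylcyclohexyl]-3-methylpenta-2,4-dienenitrile | N#C/C=C(C)/C=C/[C@]1(O)C(C)(C)C[C@H](O[Si](C)(C)C(C)(C)C)C[C@]1(C)O | intermediate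
19 | (2E,4E)-5-[(1S,2S,4S)-4-[(tert-butyldimethylsilyl)oxy]-1,2-dihydroxy-2,6,6-trimethylcyclohexyl]-3-methylpenta-2,4-dienal | O=C/C=C(C)/C=C/[C@]1(O)C(C)(C)C[C@H](O[Si](C)(C)C(C)(C)C)C[C@]1(C)O | intermediate
20 | (4R,6R)-4-hydroxy-2,2,6-trimethylcyclohexan-1-one | O=C1C(C)(C)C[C@H](O)C[C@H]1C | starting material
21 | (4R,6R)-4-[(tert-butyldimethylsilyl)oxy]-2,2,6-trimethylcyclohexan-1-one | O=C1C(C)(C)C[C@H](O[Si](C)(C)C(C)(C)C)C[C@H]1C | intermediate
22 | (4R)-4-[(tert-butyldimethylsilyl)oxy]-2,6,6-trimethylcyclohex-1-en-1-yl trifluoromethanesulfonate | CC1=C(OS(=O)(=O)C(F)(F)F)C(C)(C)C[C@H](O[Si](C)(C)C(C)(C)C)C1 | intermediate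
23 | (2E)-3-methylpent-2-en-4-yn-1-ol | C#C/C(C)=C/CO | starting material
24 | (2E)-5-[(4R)-4-[(tert-butyldimethylsilyl)oxy]-2,6,6-trimethylcyclohex-1-en-1-yl]-3-methylpent-2-en-4-yn-1-ol | CC1=C(C#C/C(C)=C/CO)C(C)(C)C[C@H](O[Si](C)(C)C(C)(C)C)C1 | intermediate
25 | (2E)-5-[(4R)-4-[(tert-butyldimethylsilyl)oxy]-2,6,6-trimethylcyclohex-1-en-1-yl]-3-methylpent-2-en-4-ynal | CC1=C(C#C/C(C)=C/C=O)C(C)(C)C[C@H](O[Si](C)(C)C(C)(C)C)C1 | intermediate
26 | (2E,4E,6E)-2,7-dimethylocta-2,4,6-trienedial | O=C/C(C)=C/C=C/C=C(C)/C=O | starting material
27 | (2E,4E,6E)-2,7-dimethylocta-2,4,6-triene-1,8-diol | OC/C(C)=C/C=C/C=C(C)/CO | intermediate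
28 | (2E,4E,6E)-1,8-dibromo-2,7-dimethylocta-2,4,6-triene | BrC/C(C)=C/C=C/C=C(C)/CBr | intermediate
29 | tetraethyl [(2E,4E,6E)-2,7-dimethylocta-2,4,6-triene-1,8-diyl]bis(phosphonate) | CCOP(=O)(OCC)C/C(C)=C/C=C/C=C(C)/CP(=O)(OCC)OCC | intermediate
30 | diethyl [(2E,4E,6E,8E,10E)-13-[(4R)-4-[(tert-butyldimethylsilyl)oxy]-2,6,6-trimethylcyclohex-1-en-1-yl]-2,7,11-trimethyltrideca-2,4,6,8,10-pentaen-12-yn-1-yl]phosphonate | CC1=C(C#C/C(C)=C/C=C/C(C)=C/C=C/C=C(C)/CP(=O)(OCC)OCC)C(C)(C)C[C@H](O[Si](C)(C)C(C)(C)C)C1 | intermediate
31 | (3S,5S,6S,3'R)-3,3'-bis[(tert-butyldimethylsilyl)oxy]-7',8'-didehydro-5,6-dihydro-β,β-carotene-5,6-diol | CC1=C(C#C/C(C)=C/C=C/C(C)=C/C=C/C=C(C)/C=C/C=C(C)/C=C/[C@]2(O)C(C)(C)C[C@H](O[Si](C)(C)C(C)(C)C)C[C@]2(C)O)C(C)(C)C[C@H](O[Si](C)(C)C(C)(C)C)C1 | intermediate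
32 | (3S,5S,6S,3'R)-7',8'-didehydro-5,6-dihydro-β,β-carotene-3,5,6,3'-tetrol | CC1=C(C#C/C(C)=C/C=C/C(C)=C/C=C/C=C(C)/C=C/C=C(C)/C=C/[C@]2(O)C(C)(C)C[C@H](O)C[C@]2(C)O)C(C)(C)C[C@H](O)C1 | target

## Step count and least certain steps

Total step count: 23. Longest linear sequence: 15 steps (steps 1 to 13, then 22 and 23).

**Step 5 (key step).** The α-methyl group of 8 and the 4-methyl group of 7 crowd the bond between C1 and C6. Ring closure may therefore lag behind the Michael addition, an uncatalysed racemic pathway may compete, and the catalyst may discriminate the dienolate faces poorly. Fallback from 7: control by a covalently bound auxiliary instead of a catalyst. 7 is combined under Et3N catalysis in CH2Cl2 with (4S)-4-benzyl-3-(2-methylprop-2-enoyl)-1,3-oxazolidin-2-one F1, made in one step from the commercial oxazolidinone and methacryloyl chloride. This should give the imide adduct (4S)-4-benzyl-3-{[(1S,4R)-4-hydroxy-5,8-dimethyl-3-oxo-2-oxabicyclo[2.2.2]oct-5-en-8-yl]carbonyl}-1,3-oxazolidin-2-one F2. The two bridgehead antipodes are now diastereomers and can be separated even if induction is modest; the enantiomeric auxiliary is used if it matches better. LiSEt in THF at 0 °C then gives S-ethyl (1S,4R)-4-hydroxy-5,8-dimethyl-3-oxo-2-oxabicyclo[2.2.2]oct-5-ene-8-carbothioate F3, and Fukuyama reduction (Et3SiH, Pd/C, acetone) returns to the route at 9.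

**Step 6.** Hydrazone formation at the neopentyl-type aldehyde may be incomplete, and the β-hydroxy aldehyde may open by retro-aldol cleavage or the lactone may lose CO2 on warming. Fallback from 9: ethane-1,2-dithiol and BF3·OEt2 in CH2Cl2 at 0 °C give (1S,4R)-8-(1,3-dithiolan-2-yl)-4-hydroxy-5,8-dimethyl-2-oxabicyclo[2.2.2]oct-5-en-3-one F4. Desulfurisation with deactivated Raney Ni in EtOH at rt returns to the route at 11.

**Step 8.** Once the lactone has opened, hydride may be delivered to the fully substituted C5, or the oxirane may migrate towards C6 (Payne-type), which would place oxygen on C4. Fallback from 11: Mukaiyama hydration (Mn(dpm)3 cat., PhSiH3, O2, iPrOH, 0 °C) adds hydrogen to C4 and traps the tertiary C5 radical with oxygen from the open lactone face. This gives (1S,4S,5S)-4,5-dihydroxy-5,8,8-trimethyl-2-oxabicyclo[2.2.2]octan-3-one F5 with no oxirane involved, and LiAlH4 in THF then reduces only the lactone, returning to the route at 13.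

**Step 10.** The primary silyl ether is neopentyl-like, so discrimination from the secondary one may be poor, with loss of both groups or silyl migration to a neighbouring hydroxyl. Fallback from 12: the two oxygens are differentiated before reduction instead of after. Methanolysis of the strained lactone (NaOMe cat., MeOH, 0 °C) gives methyl (1S,2S,5S,6S)-2,5-dihydroxy-1,3,3-trimethyl-7-oxabicyclo[4.1.0]heptane-2-carboxylate F6. Silylation of the freed secondary hydroxyl (TBSCl, imidazole, DMF) gives methyl (1S,2S,5S,6S)-5-[(tert-butyldimethylsilyl)oxy]-2-hydroxy-1,3,3-trimethyl-7-oxabicyclo[4.1.0]heptane-2-carboxylate F7. LiAlH4 in THF then reduces the ester and opens the oxirane at C4, returning to the route at 15.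

**Step 12.** Addition to the aldehyde between two quaternary carbons may be slow, so that proton transfer from the hydroxyls starts retro-aldol cleavage of the C5–C6 bond or α-ketol ring expansion; the 9E/9Z ratio may also be unfavourable. Fallback from 16: a neutral stabilised ylide, Ph3P=CHC(O)CH3 in toluene at 80 °C, forms C7=C8 without base and gives (3E)-4-[(1S,2S,4S)-4-[(tert-butyldimethylsilyl)oxy]-1,2-dihydroxy-2,6,6-trimethylcyclohexyl]but-3-en-2-one F8. Horner–Wadsworth–Emmons reaction of this ketone with diethyl cyanomethylphosphonate (NaH, THF) builds C9=C10 and returns to the route at 18 after separation of the 9Z isomer.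

## Further compounds

F1 | step 5 | (4S)-4-benzyl-3-(2-methylprop-2-enoyl)-1,3-oxazolidin-2-one | CC(=C)C(=O)N1[C@@H](Cc2ccccc2)COC1=O
F2 | step 5 | (4S)-4-benzyl-3-{[(1S,4R)-4-hydroxy-5,8-dimethyl-3-oxo-2-oxabicyclo[2.2.2]oct-5-en-8-yl]carbonyl}-1,3-oxazolidin-2-one | O=C1O[C@@H]2C=C(C)[C@@]1(O)C(C)(C(=O)N3[C@@H](Cc4ccccc4)COC3=O)C2
F3 | step 5 | S-ethyl (1S,4R)-4-hydroxy-5,8-dimethyl-3-oxo-2-oxabicyclo[2.2.2]oct-5-ene-8-carbothioate | O=C1O[C@@H]2C=C(C)[C@@]1(O)C(C)(C(=O)SCC)C2
F4 | step 6 | (1S,4R)-8-(1,3-dithiolan-2-yl)-4-hydroxy-5,8-dimethyl-2-oxabicyclo[2.2.2]oct-5-en-3-one | O=C1O[C@@H]2C=C(C)[C@@]1(O)C(C)(C3SCCS3)C2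
F5 | step 8 | (1S,4S,5S)-4,5-dihydroxy-5,8,8-trimethyl-2-oxabicyclo[2.2.2]octan-3-one | O=C1O[C@@H]2C[C@](C)(O)[C@@]1(O)C(C)(C)C2
F6 | step 10 | methyl (1S,2S,5S,6S)-2,5-dihydroxy-1,3,3-trimethyl-7-oxabicyclo[4.1.0]heptane-2-carboxylate | COC(=O)[C@]1(O)C(C)(C)C[C@H](O)[C@@H]2O[C@]12C
F7 | step 10 | methyl (1S,2S,5S,6S)-5-[(tert-butyldimethylsilyl)oxy]-2-hydroxy-1,3,3-trimethyl-7-oxabicyclo[4.1.0]heptane-2-carboxylate | COC(=O)[C@]1(O)C(C)(C)C[C@H](O[Si](C)(C)C(C)(C)C)[C@@H]2O[C@]12C
F8 | step 12 | (3E)-4-[(1S,2S,4S)-4-[(tert-butyldimethylsilyl)oxy]-1,2-dihydroxy-2,6,6-trimethylcyclohexyl]but-3-en-2-one | CC(=O)/C=C/[C@]1(O)C(C)(C)C[C@H](O[Si](C)(C)C(C)(C)C)C[C@]1(C)O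
A1 | alternative 1 | ethyl (2E,4E,6E)-9-[(4R)-4-[(tert-butyldimethylsilyl)oxy]-2,6,6-trimethylcyclohex-1-en-1-yl]-3,7-dimethylnona-2,4,6-trien-8-ynoate | CC1=C(C#C/C(C)=C/C=C/C(C)=C/C(=O)OCC)C(C)(C)C[C@H](O[Si](C)(C)C(C)(C)C)C1
A2 | alternative 1 | {[(1R)-4-(buta-1,3-diyn-1-yl)-3,5,5-trimethylcyclohex-3-en-1-yl]oxy}(tert-butyl)dimethylsilane | CC1=C(C#CC#C)C(C)(C)C[C@H](O[Si](C)(C)C(C)(C)C)C1
A3 | alternative 1 | ethyl (2E,4E)-5-iodo-3-methylpenta-2,4-dienoate | CCOC(=O)/C=C(C)/C=C/I
A4 | alternative 2 | 3,5-cyclic carbonate of (3S,5S,6S)-3,5,6-trihydroxy-5,6-dihydro-β-ionone | CC(=O)/C=C/[C@]1(O)C(C)(C)C[C@H]2C[C@]1(C)OC(=O)O2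
A5 | alternative 2 | (3S,5R,6S)-3-[(tert-butoxycarbonyl)oxy]-5,6-epoxy-5,6-dihydro-β-ionone | CC(=O)/C=C/[C@@]12O[C@]1(C)C[C@@H](OC(=O)OC(C)(C)C)CC2(C)C
A6 | alternative 3 | tert-butyl{[(1R)-4-[(3E)-5,5-diethoxy-3-methylpent-3-en-1-yn-1-yl]-3,5,5-trimethylcyclohex-3-en-1-yl]oxy}dimethylsilane | CC1=C(C#C/C(C)=C/C(OCC)OCC)C(C)(C)C[C@H](O[Si](C)(C)C(C)(C)C)C1
A7 | alternative 3 | (2E)-1-[(4R)-4-[(tert-butyldimethylsilyl)oxy]-2,6,6-trimethylcyclohex-1-en-1-yl]-4,4-diethoxy-2-methylbut-2-en-1-one | CC1=C(C(=O)/C(C)=C/C(OCC)OCC)C(C)(C)C[C@H](O[Si](C)(C)C(C)(C)C)C1
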